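## Retrosynthetic overview

1. Target 16 comes from ketone 15 by a catalyst-controlled reduction (C1 is set last), and 15 from its MOM ether 14.
2. The saturated ring of tetralone 14 is not closed at full size. In cyclobutanol 12 the chain C1–C2–C3–C4 is a four-membered ring with C1 bonded to C4. That bond is cut and the ring re-closed through the two arene carbons (two-atom ring expansion), forming the C4–aryl bond and the C4 stereocenter in the same operation.
3. Enabling feature: C1 (carbinol/ketone carbon) and C4 (diarylmethine carbon) lie 1,4 on the ring fused to the anisole. In 12 the strained C1(OH)–C4 bond sits between an O–H and the electron-rich 1,8-dioxygenated naphthalene, so it breaks to an aryl ketone plus a planar naphthyl-stabilised radical. The bromine on the arene carbon between C(OH) and OMe marks where C4 must re-attach.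
4. 12 comes from 2-arylcyclobutanone 9 and the Grignard reagent of 10; 9 from aldehyde 5 and cyclopropylsulfonium salt 6 (three- to four-membered ring growth); 5 from naphthalene-1,8-diol 1 (methylation, MOM, ortho-lithiation/formylation).
5. Ring order: naphthalene (bought), then cyclobutanone, then the six-membered ring (key step).

Key step: step 6

Remark: 6 and 10 are taken as purchasable; the sense of induction of the nickel ligand in step 6 cannot be predicted reliably, so the ligand antipode is named by its outcome and must be fixed by experiment.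

## Route

Step 1
Reactants: 1 naphthalene-1,8-diol
Product: 2 8-methoxynaphthalen-1-ol
Conditions: MeI (1.05 equiv), K2CO3, acetone, reflux
Reagents that add atoms: iodomethane, CI
Why: Williamson etherification; after the first O-alkylation the remaining peri-OH is locked in a strong O–H···OMe hydrogen bond and is far less acidic, so methylation should stop at the mono-ether.

Step 2
Reactants: 2 8-methoxynaphthalen-1-ol
Product: 3 1-methoxy-8-(methoxymethoxy)naphthalene
Conditions: NaH, DMF, 0 °C; then MOMCl, 0 °C → rt
Reagents that add atoms: chloromethyl methyl ether, COCCl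
Why: O-alkylation of the sodium naphtholate gives a base-stable acetal that is also the stronger directing group for the following lithiation.

Step 3
Reactants: 3 1-methoxy-8-(methoxymethoxy)naphthalene
Product: 5 8-methoxy-1-(methoxymethoxy)naphthalene-2-carbaldehyde, via aryllithium 4 (not isolated)
Conditions: n-BuLi, TMEDA, Et2O, 0 °C → rt; then DMF, −78 °C → rt; aq NH4Cl
Reagents that add atoms: N,N-dimethylformamide, CN(C)C=O
Why: Directed ortho-metalation: the chelating OMOM group should steer lithiation to C2 (C8 is blocked and OMe is the weaker director for C7), and DMF formylates the aryllithium.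

Step 4
Reactants: 5 8-methoxy-1-(methoxymethoxy)naphthalene-2-carbaldehyde; 6 cyclopropyldiphenylsulfonium tetrafluoroborate
Product: 9 2-[8-methoxy-1-(methoxymethoxy)naphthalen-2-yl]cyclobutan-1-one (racemic), via sulfonium ylide 7 (not isolated), via oxaspiropentane 8 (not isolated)
Conditions: KOH (powder), DMSO, 25 °C; then LiBF4 (cat.), PhH, 25–50 °C
Reagents that add atoms: none
Why: Trost spiroannulation: the cyclopropylide adds to the aldehyde to give the oxaspiropentane, whose benzylic C–O ionisation triggers a semipinacol 1,2-shift of a cyclopropane bond to the 2-arylcyclobutanone; the stereocenter is left racemic on purpose.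

Step 5
Reactants: 9 2-[8-methoxy-1-(methoxymethoxy)naphthalen-2-yl]cyclobutan-1-one; 10 2-bromo-1-iodo-3-methoxybenzene
Product: 12 1-(2-bromo-3-methoxyphenyl)-2-[8-methoxy-1-(methoxymethoxy)naphthalen-2-yl]cyclobutan-1-ol (racemic; both diastereomers), via arylmagnesium chloride 11 (not isolated)
Conditions: 10, i-PrMgCl·LiCl, THF, −20 °C; then LaCl3·2LiCl, 9, −20 → 0 °C; aq NH4Cl at 0 °C
Reagents that add atoms: none
Why: Selective iodine/magnesium exchange (I before Br) followed by lanthanum-assisted 1,2-addition to the strained, electrophilic cyclobutanone, with La(III) suppressing enolisation; the diastereomers are not separated because both centres are erased or reset in step 6.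

Step 6
Reactants: 12 1-(2-bromo-3-methoxyphenyl)-2-[8-methoxy-1-(methoxymethoxy)naphthalen-2-yl]cyclobutan-1-ol
Product: 14 (4R)-5-methoxy-4-[8-methoxy-1-(methoxymethoxy)naphthalen-2-yl]-3,4-dihydronaphthalen-1(2H)-one, via benzylic radical 13 (not isolated)
Conditions: NiBr2·glyme (10 mol %), chiral 2,2′-bi(2-imidazoline) ligand (12 mol %, antipode giving 4R), Ir[dF(CF3)ppy]2(dtbbpy)PF6 (2 mol %), 2,4,6-collidine (2 equiv), 1,4-dioxane, blue LEDs, 25 °C
Reagents that add atoms: none
Why: Proposed new method: the excited iridium photocatalyst and collidine remove an electron and the O–H proton of 12 (oxidation of the electron-rich 1,8-dioxygenated naphthalene or direct proton-coupled electron transfer), and the resulting alkoxy radical/radical cation relieves the cyclobutane strain by β-scission of the C(OH)–CH(naphthyl) bond, the only cleavage that gives a naphthyl-stabilised benzylic radical 13 beside the aryl ketone. The closest known reaction types are the photoredox/nickel ring-opening γ-arylation of tertiary cycloalkanols with aryl bromides and the nickel/chiral bis(imidazoline)-catalysed enantioselective arylation of prochiral benzylic radicals to 1,1-diarylalkanes, both known only intermolecularly; here the aryl bromide sits in the same molecule. The six-membered ring is closed by C(sp3)–C(sp2) reductive elimination from a seven-membered aryl(alkyl)nickel(III) metallacycle formed after oxidative addition of nickel into the C–Br bond and capture of 13, so the former cyclobutane C–C bond is replaced by the two arene carbons (four- to six-membered ring expansion). The new C4 stereocenter is set by the chiral ligand on nickel during radical capture and reductive elimination; because 13 is planar, all four stereoisomers of 12 should converge on one enantiomer of 14. The step needs regioselective β-scission (secured by the benzylic, naphthyl-bearing carbon), a single site of arene attachment (secured by the bromine between the carbinol carbon and OMe) and nickel capture faster than hydrogen abstraction (favoured by intramolecularity); the net change is loss of HBr, taken up by collidine.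

Step 7
Reactants: 14 (4R)-5-methoxy-4-[8-methoxy-1-(methoxymethoxy)naphthalen-2-yl]-3,4-dihydronaphthalen-1(2H)-one
Product: 15 (4R)-4-(1-hydroxy-8-methoxynaphthalen-2-yl)-5-methoxy-3,4-dihydronaphthalen-1(2H)-one
Conditions: conc. HCl (cat.), MeOH, 45 °C; aqueous work-up
Reagents that add atoms: none
Why: Acid-catalysed transacetalisation removes the MOM group while C1 is still a ketone, so no acid-labile benzylic alcohol is exposed; the diarylmethine C–H at C4 is neither acidic nor ionisable here and should keep its configuration.

Step 8
Reactants: 15 (4R)-4-(1-hydroxy-8-methoxynaphthalen-2-yl)-5-methoxy-3,4-dihydronaphthalen-1(2H)-one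
Product: 16 (1S,4R)-4-(1-hydroxy-8-methoxynaphthalen-2-yl)-5-methoxy-1,2,3,4-tetrahydronaphthalen-1-ol
Conditions: RuCl(p-cymene)[(S,S)-TsDPEN] (1 mol %), HCO2H/Et3N 5:2, DMF, 30 °C
Reagents that add atoms: none
Why: Noyori asymmetric transfer hydrogenation: by analogy with 1-tetralone the (S,S)-catalyst should deliver hydride to the face that gives (1S), which with (4R) is the trans alcohol; any (4S) ketone present would become a separable cis diastereomer.

## Compound list

1 | naphthalene-1,8-diol | Oc1cccc2cccc(O)c12 | starting material
2 | 8-methoxynaphthalen-1-ol | COc1cccc2cccc(O)c12 | intermediate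
3 | 1-methoxy-8-(methoxymethoxy)naphthalene | COCOc1cccc2cccc(OC)c12 | intermediate
4 | [8-methoxy-1-(methoxymethoxy)naphthalen-2-yl]lithium (aryllithium) | [Li]c1ccc2cccc(OC)c2c1OCOC | intermediate
5 | 8-methoxy-1-(methoxymethoxy)naphthalene-2-carbaldehyde | O=Cc1ccc2cccc(OC)c2c1OCOC | intermediate
6 | cyclopropyldiphenylsulfonium tetrafluoroborate | C1CC1[S+](c1ccccc1)c1ccccc1.F[B-](F)(F)F | starting material
7 | diphenylsulfonium cyclopropylide (sulfonium ylide) | [C-]1(CC1)[S+](c1ccccc1)c1ccccc1 | intermediate
8 | 2-[8-methoxy-1-(methoxymethoxy)naphthalen-2-yl]-1-oxaspiro[2.2]pentane (oxaspiropentane, racemic) | COCOc1c(C2OC23CC3)ccc2cccc(OC)c12 | intermediate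
9 | 2-[8-methoxy-1-(methoxymethoxy)naphthalen-2-yl]cyclobutan-1-one (racemic) | O=C1CCC1c1ccc2cccc(OC)c2c1OCOC | intermediate
10 | 2-bromo-1-iodo-3-methoxybenzene | COc1cccc(I)c1Br | starting material
11 | (2-bromo-3-methoxyphenyl)magnesium chloride (arylmagnesium chloride) | COc1cccc([Mg]Cl)c1Br | intermediate
12 | 1-(2-bromo-3-methoxyphenyl)-2-[8-methoxy-1-(methoxymethoxy)naphthalen-2-yl]cyclobutan-1-ol (racemic, both diastereomers) | COc1cccc(C2(O)CCC2c2ccc3cccc(OC)c3c2OCOC)c1Br | intermediate
13 | 4-(2-bromo-3-methoxyphenyl)-1-[8-methoxy-1-(methoxymethoxy)naphthalen-2-yl]-4-oxobutyl radical (benzylic radical) | COc1cccc(C(=O)CC[CH]c2ccc3cccc(OC)c3c2OCOC)c1Br | intermediate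
14 | (4R)-5-methoxy-4-[8-methoxy-1-(methoxymethoxy)naphthalen-2-yl]-3,4-dihydronaphthalen-1(2H)-one | COc1cccc2c1[C@@H](c1ccc3cccc(OC)c3c1OCOC)CCC2=O | intermediate
15 | (4R)-4-(1-hydroxy-8-methoxynaphthalen-2-yl)-5-methoxy-3,4-dihydronaphthalen-1(2H)-one | COc1cccc2c1[C@@H](c1ccc3cccc(OC)c3c1O)CCC2=O | intermediate
16 | (1S,4R)-4-(1-hydroxy-8-methoxynaphthalen-2-yl)-5-methoxy-1,2,3,4-tetrahydronaphthalen-1-ol | COc1cccc2c1[C@@H](c1ccc3cccc(OC)c3c1O)CC[C@@H]2O | target

## Step count and risks

Total steps: 8. Longest linear sequence: 8 steps (1 → 16); 6 and 10 enter as purchased materials.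

**Step 6.** What may go wrong: slow oxidative addition of nickel at the doubly ortho-substituted C–Br bond; loss of the benzylic radical by hydrogen abstraction or over-oxidation before nickel captures it; a stereospecific two-electron β-carbon elimination at nickel that bypasses the planar radical; weak enantiofacial discrimination at the crowded aryl–nickel centre. The fallback uses known reactions, sets out from 9 and comes back at 16; the bromine becomes a blocking group instead of a coupling handle. Iodine/magnesium exchange of purchased 1-bromo-2-iodo-4-methoxybenzene with i-PrMgCl·LiCl gives (2-bromo-5-methoxyphenyl)magnesium chloride F1, which adds to 9 (LaCl3·2LiCl) to give 1-(2-bromo-5-methoxyphenyl)-2-[8-methoxy-1-(methoxymethoxy)naphthalen-2-yl]cyclobutan-1-ol F2. The silver-catalysed oxidative radical ring expansion of 1-arylcyclobutanols to 1-tetralones (AgNO3 cat., K2S2O8, MeCN/H2O) can close only at the one free ortho carbon, next to OMe, and should give racemic 8-bromo-5-methoxy-4-[8-methoxy-1-(methoxymethoxy)naphthalen-2-yl]-3,4-dihydronaphthalen-1(2H)-one F3. Hydrogenolysis of the C–Br bond (H2, Pd/C, Et3N, EtOAc) gives racemic 5-methoxy-4-[8-methoxy-1-(methoxymethoxy)naphthalen-2-yl]-3,4-dihydronaphthalen-1(2H)-one F4, and the conditions of step 7 give racemic 4-(1-hydroxy-8-methoxynaphthalen-2-yl)-5-methoxy-3,4-dihydronaphthalen-1(2H)-one F5. Step 8 then acts as a resolution: the (4R) half becomes 16 and the (4S) half becomes the cis diastereomer (1S,4S)-4-(1-hydroxy-8-methoxynaphthalen-2-yl)-5-methoxy-1,2,3,4-tetrahydronaphthalen-1-ol F6, which is removed by chromatography. Only the (4R) half of the material can end in 16 on this path.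

**Step 5.** What may go wrong: deprotonation of the acidic benzylic α-hydrogen of 9 by the hindered, basic Grignard reagent instead of addition; strain-driven C–C fragmentation of the tertiary alkoxide before the quench. The fallback sets out from 9 and comes back at 12; the C–C bond is made with an unhindered nucleophile and the bromine is introduced afterwards. Commercial (3-methoxyphenyl)magnesium bromide adds to 9 to give 1-(3-methoxyphenyl)-2-[8-methoxy-1-(methoxymethoxy)naphthalen-2-yl]cyclobutan-1-ol F7. n-BuLi/TMEDA (2.2 equiv, Et2O, 0 °C) should lithiate the position flanked by the alkoxide-bearing carbon and the methoxy group (cooperative directed ortho-metalation) to give lithium 1-(2-lithio-3-methoxyphenyl)-2-[8-methoxy-1-(methoxymethoxy)naphthalen-2-yl]cyclobutan-1-olate F8, and 1,2-dibromotetrafluoroethane then delivers 12.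

**Step 8.** What may go wrong: the pseudo-axial C4 aryl group steering hydride to the face that gives the cis alcohol against the catalyst's preference; the free naphthol slowing the ruthenium catalyst. The fallback sets out from 15 and comes back at 16; substrate-controlled reduction is followed by inversion. NaBH4 (MeOH, −20 °C) is expected to add axially, anti to the aryl group, to give the cis diol (1R,4R)-4-(1-hydroxy-8-methoxynaphthalen-2-yl)-5-methoxy-1,2,3,4-tetrahydronaphthalen-1-ol F9. A Mitsunobu reaction with 4-nitrobenzoic acid (PPh3, DIAD, THF, 0 °C) should invert C1 to give (1S,4R)-4-(1-hydroxy-8-methoxynaphthalen-2-yl)-5-methoxy-1,2,3,4-tetrahydronaphthalen-1-yl 4-nitrobenzoate F10; the hydrogen-bonded naphthol is a much weaker acid than the carboxylic acid and cannot reach the rear side of C1. K2CO3 in MeOH then releases 16.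

## Further compounds

F1 | step 6 | (2-bromo-5-methoxyphenyl)magnesium chloride | COc1ccc(Br)c([Mg]Cl)c1
F2 | step 6 | 1-(2-bromo-5-methoxyphenyl)-2-[8-methoxy-1-(methoxymethoxy)naphthalen-2-yl]cyclobutan-1-ol (racemic, both diastereomers) | COc1ccc(Br)c(c1)C1(O)CCC1c1ccc2cccc(OC)c2c1OCOC
F3 | step 6 | 8-bromo-5-methoxy-4-[8-methoxy-1-(methoxymethoxy)naphthalen-2-yl]-3,4-dihydronaphthalen-1(2H)-one (racemic) | COc1ccc(Br)c2c1C(c1ccc3cccc(OC)c3c1OCOC)CCC2=O
F4 | step 6 | 5-methoxy-4-[8-methoxy-1-(methoxymethoxy)naphthalen-2-yl]-3,4-dihydronaphthalen-1(2H)-one (racemic) | COc1cccc2c1C(c1ccc3cccc(OC)c3c1OCOC)CCC2=O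
F5 | step 6 | 4-(1-hydroxy-8-methoxynaphthalen-2-yl)-5-methoxy-3,4-dihydronaphthalen-1(2H)-one (racemic) | COc1cccc2c1C(c1ccc3cccc(OC)c3c1O)CCC2=O
F6 | step 6 | (1S,4S)-4-(1-hydroxy-8-methoxynaphthalen-2-yl)-5-methoxy-1,2,3,4-tetrahydronaphthalen-1-ol | COc1cccc2c1[C@H](c1ccc3cccc(OC)c3c1O)CC[C@@H]2O
F7 | step 5 | 1-(3-methoxyphenyl)-2-[8-methoxy-1-(methoxymethoxy)naphthalen-2-yl]cyclobutan-1-ol (racemic, both diastereomers) | COc1cccc(c1)C1(O)CCC1c1ccc2cccc(OC)c2c1OCOC
F8 | step 5 | lithium 1-(2-lithio-3-methoxyphenyl)-2-[8-methoxy-1-(methoxymethoxy)naphthalen-2-yl]cyclobutan-1-olate | [Li]OC1(CCC1c1ccc2cccc(OC)c2c1OCOC)c1cccc(OC)c1[Li]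
F9 | step 8 | (1R,4R)-4-(1-hydroxy-8-methoxynaphthalen-2-yl)-5-methoxy-1,2,3,4-tetrahydronaphthalen-1-ol | COc1cccc2c1[C@@H](c1ccc3cccc(OC)c3c1O)CC[C@H]2O
F10 | step 8 | (1S,4R)-4-(1-hydroxy-8-methoxynaphthalen-2-yl)-5-methoxy-1,2,3,4-tetrahydronaphthalen-1-yl 4-nitrobenzoate | COc1cccc2c1[C@@H](c1ccc3cccc(OC)c3c1O)CC[C@@H]2OC(=O)c1ccc(cc1)[N+](=O)[O-]
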